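(The readings are calculated with constants of no real substance, and the scatter is random.)

If target stalls in this flask while substrate remains, I watch the pool, [substrate] + [target], as a fraction of the charge.

all flasks: substrate 2.4 M; gas phase 200 mM (held)

| flask | remark | time |
|---|---|---|
| elm | the very flask that is asked about, followed so far |  |
| flask |  | 10 d |

elm run (percent of the substrate charged)

| time / d | target / % | substrate / % |
|---|---|---|
| 0.417 | 14 | 86 |
| 0.833 | 21 | 64 |
| 1.25 | 32 | 48 |
| 1.67 | 35 | 42 |
| 2.00 | 36 | 31 |
| 2.50 | 37 | 24 |
| 3.00 | 33 | 25 |

(readings scatter by 1.5 percentage points)

- percentages count the substrate that a species holds: one side product counts as two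
- at the start none of the gas is dissolved
- the numbers in the tables scatter with a standard deviation of 1.5 percentage points
- steps that have been proposed: substrate + dissolved gas <-> target; substrate + target -> side product; gas phase <-> dissolved gas; 2 dissolved gas -> self-condensation product

- zeta: doubling the saturation concentration of gas phase, all else as stated
- alpha: doubling the transfer coefficient of the gas phase, all else as stated

* target at 10 d, in percent of the substrate charged
* concentration of dissolved gas in solution at 5.0 d, in percent of saturation
* the change that raises the amount of target at 10 d, in percent of the substrate charged most ("none" if none brings more than 2 percentage points) (zeta / alpha / none)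
* amount of target at 10 d, in percent of the substrate charged, after alpha

Target reads 37% at 2.50 d, yet the pool falls from 80.0% at 1.25 d to 58.0% at 3.00 d. While the addition holds [target]/[substrate] steady, the loss of substrate + target goes as the pool squared, so the inverse pool climbs in a straight line. These two readings give 3.69 d. I call this the pool clock, the time in which the inverse pool climbs by one; it is the second-order half-life of a full pool.

The 7.00 d still to run are 1.90 clocks, so I expect a pool of 27.6%. The last two readings put 58.8% of the pool in target. I carry that share forward, so my reckoning gives 16.2% target at 10 d.

The forecast says 18% target (14% to 23%), higher than mine, with dissolved gas at 85% of saturation at 5.0 d, zeta as the best change and 19% target after alpha. Its ground is that substrate and target “drain together through the side reaction”.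

The flask gives 17.5% target, dissolved gas at 95.7% of saturation at 5.0 d, zeta as the best change (a gain of 7.5 percentage points, against 0.12 points for alpha) and 17.7% target after alpha.

    substrate + dissolved gas ⇌ target (K = 10.0 L mol⁻¹, k = 5.30 × 10⁻⁵ L mol⁻¹ s⁻¹)
    substrate + target → side product (k = 3.10 × 10⁻⁶ L mol⁻¹ s⁻¹)
    gas phase ⇌ dissolved gas, rate k3*(csat - [dissolved gas]) (kL = 1.50 × 10⁻⁴ s⁻¹)
    2 dissolved gas → self-condensation product (k = 2.00 × 10⁻⁵ L mol⁻¹ s⁻¹)

The pool in this flask at 10.0 d stands at 26.3% against my 27.6%, and target holds 66.6% of it. For the neighbouring flask charged with 0.96 M of substrate, I stretch the clock by the ratio of the charges, to 9.23 d. Counted from a full pool, that gives 48.0% at 10 d. That neighbouring flask holds 31.0% target and 15.8% substrate, a pool of 46.8%.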